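**Retrosynthetic overview**

1. The diacetoxy aldehyde terminus is finished last from 25 (alkyne → (E)-alkenylboronate → enol acetate; CH2OTBS → CHO). The bond between the chain alkene CH and its neighbouring CH2 comes from a B-alkyl Suzuki coupling of alkenyl iodide 16 with the 9-BBN adduct of vinyl carbinol acetate 23.
2. 23 comes from enynol 19 by Sharpless epoxidation, which sets the acetoxy-bearing quaternary carbon, and one-carbon opening of the epoxide to a vinyl carbinol. 16 comes from alkyne 14 by carboalumination–iodination.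
3. The only ring, the cyclohexene (C1 stereocentre, C2 CMe, C3 alkene CH, C4 and C5 CH2, C6 CMe2), is built first. A [3+3] Michael–Claisen annulation of 2-methylpentan-3-one with methyl acrylate forms C5–C6 and C2–C3 in one operation.
4. Enabling feature: C1 lies between C2 and C6, so a ketone placed on C1 makes both ring neighbours α-carbons. C6 is the Michael donor that becomes the gem-dimethyl quaternary carbon, C2 is the Claisen donor, and acrylate supplies C3–C4–C5 as a 1,3-dielectrophile.
5. Both activating carbonyls are then consumed. The C1 carbonyl accepts the side chain (Stork–Danheiser transposition). The C3 carbonyl is reduced (CBS) and excised by an allylic diazene retro-ene shift that transfers chirality from C3 to C1 and leaves the C2=C3 alkene.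

Key step: step 1

Remark: ring atoms carry the numbering of the target's cyclohexene (C1–C6 as in line 3) in all intermediates, whatever their systematic names; compounds 1, 2, 6, 17 and 18 are taken as commercially available.

**Route**

Step 1
Reactants: 1 2-methylpentan-3-one; 2 methyl acrylate
Product: 4 2,4,4-trimethylcyclohexane-1,3-dione, via Michael adduct 3 (not isolated)
Conditions: KOtBu (2.2 equiv), THF, 0 °C to rt, slow addition of 2; then aq. HCl
Reagents that add atoms: none
Why: KOtBu equilibrates the enolates of 1; the more substituted (isopropyl-side) enolate adds to methyl acrylate in a Michael reaction that forms the C5–C6 bond and the quaternary carbon, and the ethyl-side enolate of adduct 3 then closes the ring by an intramolecular Claisen (Dieckmann-type) condensation that forms the C2–C3 bond. The closest known reaction type is the consecutive Michael–Claisen [3+3] synthesis of cyclohexane-1,3-diones from ketones and acrylates, as in the preparation of 4,4-dimethylcyclohexane-1,3-dione from 3-methylbutan-2-one. The six-membered ring closes in a 6-(enolendo)-exo-trig mode. The only new stereocentre (C2 of 4) is enolisable, should form as the racemate or enol and is erased in step 2, so no control is needed. The step needs regioselectivity between the two α-carbons of 1: alkoxide-mediated Michael additions of unsymmetrical ketones go to the more substituted α-carbon (as with 2-methylcyclohexanone), and only that adduct can cyclise to a 1,3-dione that keeps an acidic hydrogen between the carbonyls, so enolate formation of 4 drives the sequence.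

Step 2
Reactants: 4 2,4,4-trimethylcyclohexane-1,3-dione
Product: 5 3-(2-methylpropoxy)-2,6,6-trimethylcyclohex-2-en-1-one
Conditions: i-BuOH, p-TsOH (cat.), toluene, reflux, Dean–Stark
Reagents that add atoms: 2-methylpropan-1-ol, CC(C)CO
Why: Acid-catalysed enol etherification (vinylogous ester formation) should occur at the less hindered carbonyl, remote from the gem-dimethyl carbon, which leaves the ketone on C1 free for the next step.

Step 3
Reactants: 5 3-(2-methylpropoxy)-2,6,6-trimethylcyclohex-2-en-1-one; 6 (4-bromobut-1-yn-1-yl)trimethylsilane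
Product: 9 2,4,4-trimethyl-3-[4-(trimethylsilyl)but-3-yn-1-yl]cyclohex-2-en-1-one, via Grignard reagent 7 (not isolated), via tertiary carbinol 8 (not isolated)
Conditions: 6, Mg, THF; CeCl3, −78 °C; 5, −78 to 0 °C; then 1 M HCl, rt
Reagents that add atoms: water, O
Why: Stork–Danheiser alkylative carbonyl transposition: the organocerium reagent from 7 adds 1,2 to the hindered, non-enolisable vinylogous ester carbonyl, and aqueous acid hydrolyses the enol ether and dehydrates to the tetrasubstituted enone, which places the chain on C1 and moves the carbonyl to C3.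

Step 4
Reactants: 9 2,4,4-trimethyl-3-[4-(trimethylsilyl)but-3-yn-1-yl]cyclohex-2-en-1-one
Product: 10 (1R)-2,4,4-trimethyl-3-[4-(trimethylsilyl)but-3-yn-1-yl]cyclohex-2-en-1-ol
Conditions: (S)-Me-CBS oxazaborolidine (0.2 equiv), catecholborane, toluene, −78 °C
Reagents that add atoms: none
Why: Corey–Bakshi–Shibata reduction: with the fully substituted alkenyl arm as the large group the (S)-oxazaborolidine should deliver hydride to the Si face and set the (R)-carbinol, and catecholborane at low temperature leaves the silylalkyne untouched.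

Step 5
Reactants: 10 (1R)-2,4,4-trimethyl-3-[4-(trimethylsilyl)but-3-yn-1-yl]cyclohex-2-en-1-ol
Product: 13 trimethyl{4-[(1S)-2,6,6-trimethylcyclohex-2-en-1-yl]but-1-yn-1-yl}silane, via sulfonylhydrazide 11 (not isolated), via allylic diazene 12 (not isolated)
Conditions: 2-nitrobenzenesulfonylhydrazide, PPh3, DEAD, N-methylmorpholine, −30 °C; then rt
Reagents that add atoms: none
Why: Myers reductive 1,3-transposition: Mitsunobu displacement inverts C3 to give 11, which loses 2-nitrobenzenesulfinic acid on warming, and allylic diazene 12 expels N2 in a suprafacial retro-ene ([1,5]-sigmatropic) shift that delivers hydrogen to C1 on the face opposite to the original hydroxyl, setting the (S)-centre and moving the alkene to C2=C3.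

Step 6
Reactants: 13 trimethyl{4-[(1S)-2,6,6-trimethylcyclohex-2-en-1-yl]but-1-yn-1-yl}silane
Product: 14 (6S)-6-(but-3-yn-1-yl)-1,5,5-trimethylcyclohex-1-ene
Conditions: K2CO3 (cat.), MeOH, rt
Reagents that add atoms: none
Why: Base-catalysed protodesilylation (methanolysis) of the alkynylsilane frees the terminal alkyne; nothing else in 13 is base-sensitive and the allylic stereocentre is not acidic.

Step 7
Reactants: 14 (6S)-6-(but-3-yn-1-yl)-1,5,5-trimethylcyclohex-1-ene
Product: 16 (6S)-6-[(3E)-4-iodo-3-methylbut-3-en-1-yl]-1,5,5-trimethylcyclohex-1-ene, via alkenylalane 15 (not isolated)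
Conditions: AlMe3, Cp2ZrCl2 (0.25 equiv), CH2Cl2, 0 °C to rt; then I2, THF, −30 °C
Reagents that add atoms: trimethylaluminium, C[Al](C)C; iodine, II
Why: Negishi zirconium-catalysed carboalumination adds Me–Al syn across the terminal alkyne with aluminium at the terminus, and iodinolysis of 15 with retention should give the (E)-2-methyl-1-iodoalkene; the trisubstituted ring alkene is inert.

Step 8
Reactants: 17 2-bromoprop-2-en-1-ol; 18 ethynyltrimethylsilane
Product: 19 2-methylidene-4-(trimethylsilyl)but-3-yn-1-ol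
Conditions: Pd(PPh3)2Cl2 (cat.), CuI (cat.), Et3N, THF, rt
Reagents that add atoms: none
Why: Sonogashira coupling of the vinyl bromide with the terminal alkyne; the free allylic alcohol is tolerated.

Step 9
Reactants: 19 2-methylidene-4-(trimethylsilyl)but-3-yn-1-ol
Product: 20 [(2R)-2-[(trimethylsilyl)ethynyl]oxiran-2-yl]methanol
Conditions: Ti(OiPr)4 (cat.), D-(−)-diethyl tartrate, t-BuOOH, 4 Å MS, CH2Cl2, −20 °C
Reagents that add atoms: tert-butyl hydroperoxide, CC(C)(C)OO
Why: Sharpless asymmetric epoxidation of a 2-substituted allylic alcohol: with D-(−)-diethyl tartrate the oxygen should be delivered to the face that gives the (R)-epoxide, whose oxygen-bearing carbon becomes the quaternary stereocentre of the target.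

Step 10
Reactants: 20 [(2R)-2-[(trimethylsilyl)ethynyl]oxiran-2-yl]methanol
Product: 21 tert-butyldimethyl{[(2S)-2-[(trimethylsilyl)ethynyl]oxiran-2-yl]methoxy}silane
Conditions: TBSCl, imidazole, CH2Cl2, 0 °C
Reagents that add atoms: tert-butyldimethylsilyl chloride, CC(C)(C)[Si](C)(C)Cl
Why: Imidazole-mediated silylation of the primary alcohol; the stereocentre is untouched (the descriptor changes only by priority) and no free alkoxide remains for the next step.

Step 11
Reactants: 21 tert-butyldimethyl{[(2S)-2-[(trimethylsilyl)ethynyl]oxiran-2-yl]methoxy}silane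
Product: 22 (3R)-3-{[tert-butyl(dimethyl)silyl]oxymethyl}-5-(trimethylsilyl)pent-1-en-4-yn-3-ol
Conditions: Me3S+ I− (3.5 equiv), n-BuLi (3.3 equiv), THF, −10 °C to rt
Reagents that add atoms: trimethylsulfonium iodide, C[S+](C)C.[I-]
Why: One-carbon homologation of an epoxide to an allylic alcohol with excess dimethylsulfonium methylide: the ylide opens the epoxide at the unhindered CH2 and the β-oxido sulfonium salt eliminates dimethyl sulfide to give the vinyl carbinol; the C–O bond of the stereocentre is not broken, so its configuration is retained.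

Step 12
Reactants: 22 (3R)-3-{[tert-butyl(dimethyl)silyl]oxymethyl}-5-(trimethylsilyl)pent-1-en-4-yn-3-ol
Product: 23 (3R)-3-{[tert-butyl(dimethyl)silyl]oxymethyl}-5-(trimethylsilyl)pent-1-en-4-yn-3-yl acetate
Conditions: Ac2O, DMAP, Et3N, CH2Cl2, rt to 40 °C
Reagents that add atoms: acetic anhydride, CC(=O)OC(C)=O
Why: DMAP-catalysed acetylation of the tertiary alcohol installs the final tertiary acetate early, so this oxygen needs no protecting group later.

Step 13
Reactants: 23 (3R)-3-{[tert-butyl(dimethyl)silyl]oxymethyl}-5-(trimethylsilyl)pent-1-en-4-yn-3-yl acetate; 16 (6S)-6-[(3E)-4-iodo-3-methylbut-3-en-1-yl]-1,5,5-trimethylcyclohex-1-ene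
Product: 25 (3R,6E)-3-{[tert-butyl(dimethyl)silyl]oxymethyl}-7-methyl-1-(trimethylsilyl)-9-[(1S)-2,6,6-trimethylcyclohex-2-en-1-yl]non-6-en-1-yn-3-yl acetate, via alkylborane 24 (not isolated)
Conditions: 23, 9-BBN, THF, 0 °C to rt; then 16, Pd(dppf)Cl2 (cat.), AsPh3, aq. K3PO4, DMF, rt
Reagents that add atoms: none
Why: B-alkyl Suzuki–Miyaura coupling: 9-BBN should hydroborate the monosubstituted alkene at its terminal carbon far faster than the silylated alkyne, and alkylborane 24 couples with alkenyl iodide 16 with retention of the (E)-geometry; both stereocentres are remote from the reacting atoms.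

Step 14
Reactants: 25 (3R,6E)-3-{[tert-butyl(dimethyl)silyl]oxymethyl}-7-methyl-1-(trimethylsilyl)-9-[(1S)-2,6,6-trimethylcyclohex-2-en-1-yl]non-6-en-1-yn-3-yl acetate
Product: 26 (3R,6E)-3-{[tert-butyl(dimethyl)silyl]oxymethyl}-7-methyl-9-[(1S)-2,6,6-trimethylcyclohex-2-en-1-yl]non-6-en-1-yn-3-yl acetate
Conditions: AgNO3 (0.1 equiv), acetone/H2O, rt, dark
Reagents that add atoms: none
Why: Silver-catalysed protodesilylation is selective for the alkynyl C–Si bond and is neutral, so the tertiary acetate and the silyl ether should survive.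

Step 15
Reactants: 26 (3R,6E)-3-{[tert-butyl(dimethyl)silyl]oxymethyl}-7-methyl-9-[(1S)-2,6,6-trimethylcyclohex-2-en-1-yl]non-6-en-1-yn-3-yl acetate
Product: 27 (1E,3R,6E)-3-{[tert-butyl(dimethyl)silyl]oxymethyl}-7-methyl-1-(4,4,5,5-tetramethyl-1,3,2-dioxaborolan-2-yl)-9-[(1S)-2,6,6-trimethylcyclohex-2-en-1-yl]nona-1,6-dien-3-yl acetate
Conditions: pinacolborane, Cp2Zr(H)Cl (10 mol%), Et3N (10 mol%), CH2Cl2, 40 °C
Reagents that add atoms: pinacolborane, [H]B1OC(C)(C)C(C)(C)O1
Why: Zirconocene hydride-catalysed hydroboration adds H–B syn and anti-Markovnikov to the terminal alkyne only, giving the (E)-alkenylboronate; the trisubstituted alkenes and the esters should not react, and a copper–boryl method is avoided because it would eliminate the propargylic acetate.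

Step 16
Reactants: 27 (1E,3R,6E)-3-{[tert-butyl(dimethyl)silyl]oxymethyl}-7-methyl-1-(4,4,5,5-tetramethyl-1,3,2-dioxaborolan-2-yl)-9-[(1S)-2,6,6-trimethylcyclohex-2-en-1-yl]nona-1,6-dien-3-yl acetate
Product: 28 (1E,3R,6E)-3-{[tert-butyl(dimethyl)silyl]oxymethyl}-7-methyl-9-[(1S)-2,6,6-trimethylcyclohex-2-en-1-yl]nona-1,6-diene-1,3-diyl diacetate
Conditions: Cu(OAc)2 (2 equiv), pyridine, 4 Å MS, MeCN, air, rt to 40 °C
Reagents that add atoms: Cu(OAc)2, CC(=O)[O-].CC(=O)[O-].[Cu+2]
Why: Chan–Lam-type oxidative C–O coupling: transmetalation of the alkenylboronate to divalent copper acetate and reductive elimination from a trivalent copper acetate should give the enol acetate with retention of the (E)-geometry, as known for alkenyltrifluoroborates with carboxylates.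

Step 17
Reactants: 28 (1E,3R,6E)-3-{[tert-butyl(dimethyl)silyl]oxymethyl}-7-methyl-9-[(1S)-2,6,6-trimethylcyclohex-2-en-1-yl]nona-1,6-diene-1,3-diyl diacetate
Product: 29 (1E,3R,6E)-3-(hydroxymethyl)-7-methyl-9-[(1S)-2,6,6-trimethylcyclohex-2-en-1-yl]nona-1,6-diene-1,3-diyl diacetate
Conditions: HF·pyridine, pyridine, THF, 0 °C
Reagents that add atoms: none
Why: Buffered fluoride desilylation removes the primary silyl ether without cleaving the enol acetate and, being weakly acidic, should not promote acetyl migration from the tertiary oxygen; 29 is oxidised without storage.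

Step 18
Reactants: 29 (1E,3R,6E)-3-(hydroxymethyl)-7-methyl-9-[(1S)-2,6,6-trimethylcyclohex-2-en-1-yl]nona-1,6-diene-1,3-diyl diacetate
Product: 30 (1E,3R,6E)-3-formyl-7-methyl-9-[(1S)-2,6,6-trimethylcyclohex-2-en-1-yl]nona-1,6-diene-1,3-diyl diacetate (CNP0244145.1)
Conditions: Dess–Martin periodinane, NaHCO3, CH2Cl2, 0 °C to rt
Reagents that add atoms: none
Why: Dess–Martin oxidation of the primary alcohol under buffered conditions should give the non-enolisable α-acetoxy aldehyde without touching either stereocentre or the enol acetate.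

**Compound list**

1 | 2-methylpentan-3-one | CCC(=O)C(C)C | starting material
2 | methyl acrylate | C=CC(=O)OC | starting material
3 | methyl 4,4-dimethyl-5-oxoheptanoate | CCC(=O)C(C)(C)CCC(=O)OC | intermediate
4 | 2,4,4-trimethylcyclohexane-1,3-dione | CC1C(=O)CCC(C)(C)C1=O | intermediate
5 | 3-(2-methylpropoxy)-2,6,6-trimethylcyclohex-2-en-1-one | CC1=C(OCC(C)C)CCC(C)(C)C1=O | intermediate
6 | (4-bromobut-1-yn-1-yl)trimethylsilane | C[Si](C)(C)C#CCCBr | starting material
7 | [4-(trimethylsilyl)but-3-yn-1-yl]magnesium bromide | C[Si](C)(C)C#CCC[Mg]Br | intermediate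
8 | 3-(2-methylpropoxy)-2,6,6-trimethyl-1-[4-(trimethylsilyl)but-3-yn-1-yl]cyclohex-2-en-1-ol (racemic) | CC1=C(OCC(C)C)CCC(C)(C)C1(O)CCC#C[Si](C)(C)C | intermediate
9 | 2,4,4-trimethyl-3-[4-(trimethylsilyl)but-3-yn-1-yl]cyclohex-2-en-1-one | CC1=C(CCC#C[Si](C)(C)C)C(C)(C)CCC1=O | intermediate
10 | (1R)-2,4,4-trimethyl-3-[4-(trimethylsilyl)but-3-yn-1-yl]cyclohex-2-en-1-ol | CC1=C(CCC#C[Si](C)(C)C)C(C)(C)CC[C@H]1O | intermediate
11 | N-{(1S)-2,4,4-trimethyl-3-[4-(trimethylsilyl)but-3-yn-1-yl]cyclohex-2-en-1-yl}-2-nitrobenzenesulfonohydrazide (alkylated on the sulfonylated nitrogen) | CC1=C(CCC#C[Si](C)(C)C)C(C)(C)CC[C@@H]1N(N)S(=O)(=O)c1ccccc1[N+](=O)[O-] | intermediate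
12 | {(1S)-2,4,4-trimethyl-3-[4-(trimethylsilyl)but-3-yn-1-yl]cyclohex-2-en-1-yl}diazene | CC1=C(CCC#C[Si](C)(C)C)C(C)(C)CC[C@@H]1N=N | intermediate
13 | trimethyl{4-[(1S)-2,6,6-trimethylcyclohex-2-en-1-yl]but-1-yn-1-yl}silane | C[Si](C)(C)C#CCC[C@@H]1C(C)=CCCC1(C)C | intermediate
14 | (6S)-6-(but-3-yn-1-yl)-1,5,5-trimethylcyclohex-1-ene | C#CCC[C@@H]1C(C)=CCCC1(C)C | intermediate
15 | dimethyl{(1E)-2-methyl-4-[(1S)-2,6,6-trimethylcyclohex-2-en-1-yl]but-1-en-1-yl}alane | C[Al](C)/C=C(\C)CC[C@@H]1C(C)=CCCC1(C)C | intermediate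
16 | (6S)-6-[(3E)-4-iodo-3-methylbut-3-en-1-yl]-1,5,5-trimethylcyclohex-1-ene | I/C=C(\C)CC[C@@H]1C(C)=CCCC1(C)C | intermediate
17 | 2-bromoprop-2-en-1-ol | OCC(Br)=C | starting material
18 | ethynyltrimethylsilane | C#C[Si](C)(C)C | starting material
19 | 2-methylidene-4-(trimethylsilyl)but-3-yn-1-ol | C=C(CO)C#C[Si](C)(C)C | intermediate
20 | [(2R)-2-[(trimethylsilyl)ethynyl]oxiran-2-yl]methanol | OC[C@]1(C#C[Si](C)(C)C)CO1 | intermediate
21 | tert-butyldimethyl{[(2S)-2-[(trimethylsilyl)ethynyl]oxiran-2-yl]methoxy}silane | CC(C)(C)[Si](C)(C)OC[C@]1(C#C[Si](C)(C)C)CO1 | intermediate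
22 | (3R)-3-{[tert-butyl(dimethyl)silyl]oxymethyl}-5-(trimethylsilyl)pent-1-en-4-yn-3-ol | C=C[C@](O)(CO[Si](C)(C)C(C)(C)C)C#C[Si](C)(C)C | intermediate
23 | (3R)-3-{[tert-butyl(dimethyl)silyl]oxymethyl}-5-(trimethylsilyl)pent-1-en-4-yn-3-yl acetate | C=C[C@](OC(C)=O)(CO[Si](C)(C)C(C)(C)C)C#C[Si](C)(C)C | intermediate
24 | (3R)-1-(9-borabicyclo[3.3.1]nonan-9-yl)-3-{[tert-butyl(dimethyl)silyl]oxymethyl}-5-(trimethylsilyl)pent-4-yn-3-yl acetate | C1CCC2CCCC1B2CC[C@](OC(C)=O)(CO[Si](C)(C)C(C)(C)C)C#C[Si](C)(C)C | intermediate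
25 | (3R,6E)-3-{[tert-butyl(dimethyl)silyl]oxymethyl}-7-methyl-1-(trimethylsilyl)-9-[(1S)-2,6,6-trimethylcyclohex-2-en-1-yl]non-6-en-1-yn-3-yl acetate | CC1=CCCC(C)(C)[C@@H]1CC/C(C)=C/CC[C@](OC(C)=O)(CO[Si](C)(C)C(C)(C)C)C#C[Si](C)(C)C | intermediate
26 | (3R,6E)-3-{[tert-butyl(dimethyl)silyl]oxymethyl}-7-methyl-9-[(1S)-2,6,6-trimethylcyclohex-2-en-1-yl]non-6-en-1-yn-3-yl acetate | CC1=CCCC(C)(C)[C@@H]1CC/C(C)=C/CC[C@](OC(C)=O)(CO[Si](C)(C)C(C)(C)C)C#C | intermediate
27 | (1E,3R,6E)-3-{[tert-butyl(dimethyl)silyl]oxymethyl}-7-methyl-1-(4,4,5,5-tetramethyl-1,3,2-dioxaborolan-2-yl)-9-[(1S)-2,6,6-trimethylcyclohex-2-en-1-yl]nona-1,6-dien-3-yl acetate | CC1=CCCC(C)(C)[C@@H]1CC/C(C)=C/CC[C@](OC(C)=O)(CO[Si](C)(C)C(C)(C)C)/C=C/B1OC(C)(C)C(C)(C)O1 | intermediate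
28 | (1E,3R,6E)-3-{[tert-butyl(dimethyl)silyl]oxymethyl}-7-methyl-9-[(1S)-2,6,6-trimethylcyclohex-2-en-1-yl]nona-1,6-diene-1,3-diyl diacetate | CC1=CCCC(C)(C)[C@@H]1CC/C(C)=C/CC[C@](OC(C)=O)(CO[Si](C)(C)C(C)(C)C)/C=C/OC(C)=O | intermediate
29 | (1E,3R,6E)-3-(hydroxymethyl)-7-methyl-9-[(1S)-2,6,6-trimethylcyclohex-2-en-1-yl]nona-1,6-diene-1,3-diyl diacetate | CC1=CCCC(C)(C)[C@@H]1CC/C(C)=C/CC[C@](OC(C)=O)(CO)/C=C/OC(C)=O | intermediate
30 | (1E,3R,6E)-3-formyl-7-methyl-9-[(1S)-2,6,6-trimethylcyclohex-2-en-1-yl]nona-1,6-diene-1,3-diyl diacetate (CNP0244145.1) | CC1=CCCC(C)(C)[C@@H]1CC/C(C)=C/CC[C@](OC(C)=O)(C=O)/C=C/OC(C)=O | target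

**Summary**

Total step count: 18. Longest linear sequence: 13 steps (steps 1–7, then 13–18); the acetate branch (steps 8–12) joins at step 13.

**Steps most likely to fail, with fallbacks**

Step 5. The hindered allylic oxyphosphonium ion may ionise, or react by SN2′ or elimination, before the bulky sulfonylhydrazide displaces it, which would erode the transfer of chirality from C3 to C1 or give diene. The fallback sets out from 10: formylation with acetic formic anhydride and pyridine should give (1R)-2,4,4-trimethyl-3-[4-(trimethylsilyl)but-3-yn-1-yl]cyclohex-2-en-1-yl formate F1, and palladium-catalysed formate hydrogenolysis (Pd(OAc)2, n-Bu3P, THF, rt) then ionises the formate with inversion by zerovalent palladium and delivers hydride from the metal to the more substituted allyl terminus C1. The hydrogen again enters anti to the original C–O bond, so the route is rejoined at 13.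

Step 16. Transmetalation of the pinacol boronate to copper may be slow, so that protodeboronation, homocoupling or slow loss of the silyl ether competes. The fallback sets out from 26: stoichiometric hydrozirconation (Cp2Zr(H)Cl, THF) should give the (E)-alkenylzirconocene chloride F2, iodinolysis (I2) gives (1E,3R,6E)-3-{[tert-butyl(dimethyl)silyl]oxymethyl}-1-iodo-7-methyl-9-[(1S)-2,6,6-trimethylcyclohex-2-en-1-yl]nona-1,6-dien-3-yl acetate F3, and an Ullmann-type vinylic substitution with CsOAc (CuI, N,N′-dimethylethylenediamine, dioxane, 80 °C) should replace iodide by acetate with retention, rejoining the route at 28.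

Step 13. The borane may also attack the silylalkyne, the alkynyl silyl group may be lost under the aqueous basic conditions and the freed alkyne may couple, or zerovalent palladium may ionise the propargylic acetate. The fallback sets out from 23 and avoids aqueous base: hydroboration with 9-BBN (via 24) and oxidation with NaBO3 should give (3R)-3-{[tert-butyl(dimethyl)silyl]oxymethyl}-1-hydroxy-5-(trimethylsilyl)pent-4-yn-3-yl acetate F4, iodination (I2, PPh3, imidazole) gives the primary iodide (3R)-3-{[tert-butyl(dimethyl)silyl]oxymethyl}-1-iodo-5-(trimethylsilyl)pent-4-yn-3-yl acetate F5, zinc insertion (Zn, LiCl, THF) gives the alkylzinc iodide F6, and a base-free Negishi coupling with 16 (Pd(OAc)2, SPhos, THF, rt) rejoins the route at 25.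

**Further compounds**

F1 | step 5 | (1R)-2,4,4-trimethyl-3-[4-(trimethylsilyl)but-3-yn-1-yl]cyclohex-2-en-1-yl formate | CC1=C(CCC#C[Si](C)(C)C)C(C)(C)CC[C@H]1OC=O
F2 | step 16 | chloro{(1E,3R,6E)-3-acetoxy-3-{[tert-butyl(dimethyl)silyl]oxymethyl}-7-methyl-9-[(1S)-2,6,6-trimethylcyclohex-2-en-1-yl]nona-1,6-dien-1-yl}zirconocene | CC1=CCCC(C)(C)[C@@H]1CC/C(C)=C/CC[C@](OC(C)=O)(CO[Si](C)(C)C(C)(C)C)/C=C/[Zr](Cl)(C1C=CC=C1)C1C=CC=C1
F3 | step 16 | (1E,3R,6E)-3-{[tert-butyl(dimethyl)silyl]oxymethyl}-1-iodo-7-methyl-9-[(1S)-2,6,6-trimethylcyclohex-2-en-1-yl]nona-1,6-dien-3-yl acetate | CC1=CCCC(C)(C)[C@@H]1CC/C(C)=C/CC[C@](OC(C)=O)(CO[Si](C)(C)C(C)(C)C)/C=C/I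
F4 | step 13 | (3R)-3-{[tert-butyl(dimethyl)silyl]oxymethyl}-1-hydroxy-5-(trimethylsilyl)pent-4-yn-3-yl acetate | OCC[C@](OC(C)=O)(CO[Si](C)(C)C(C)(C)C)C#C[Si](C)(C)C
F5 | step 13 | (3R)-3-{[tert-butyl(dimethyl)silyl]oxymethyl}-1-iodo-5-(trimethylsilyl)pent-4-yn-3-yl acetate | ICC[C@](OC(C)=O)(CO[Si](C)(C)C(C)(C)C)C#C[Si](C)(C)C
F6 | step 13 | {(3R)-3-acetoxy-3-{[tert-butyl(dimethyl)silyl]oxymethyl}-5-(trimethylsilyl)pent-4-yn-1-yl}zinc iodide | I[Zn]CC[C@](OC(C)=O)(CO[Si](C)(C)C(C)(C)C)C#C[Si](C)(C)C
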